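Ring C is cut at the C4 carbonyl, a lone carbon between C4a of ring A and C3, and at the O1–C2 bond, so it falls apart into an ortho-iodophenol, carbon monoxide and an aryl acetylene. One palladium-catalysed operation forms C4a–C4, C4–C3 and O1–C2 and closes the pyranone. The precursor is a hexasubstituted ring-A iodophenol: iodine on the future C4a, the only free hydroxyl on the future C8a, a benzyl ether on the future C5 oxygen. Its two phenolic oxygens are unveiled in turn from an aldehyde and a bromide, so no symmetric diol needs monoprotection. C3 hydroxylation and a single hydrogenolysis complete the flavonol.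

Key step: step 8

Remark: all three phenols that must survive to the end carry benzyl ethers, so one hydrogenolysis frees them together. The enaminone intermediate of the key step is drawn with E geometry; either geometry would cyclise.

Step 1
Reactants: 1 2,3,4-trimethoxybenzaldehyde
Product: 2 5-bromo-2,3,4-trimethoxybenzaldehyde
Conditions: NBS, MeCN, rt → 50 °C
Reagents that add atoms: N-bromosuccinimide, O=C1CCC(=O)N1Br
Why: Electrophilic aromatic bromination should go to C5, which is para to the 2-methoxy and ortho to the 4-methoxy group and meta to the aldehyde, whereas C6 is ortho to the aldehyde and activated only by the twisted 3-methoxy group.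

Step 2
Reactants: 2 5-bromo-2,3,4-trimethoxybenzaldehyde
Product: 4 5-bromo-2,3,4-trimethoxyphenol, via aryl formate 3 (not isolated)
Conditions: mCPBA, CH2Cl2, 0 °C → rt; then K2CO3 (cat.), MeOH, rt
Reagents that add atoms: mCPBA, O=C(OO)c1cccc(Cl)c1
Why: Baeyer–Villiger (Dakin-type) oxidation of an electron-rich benzaldehyde proceeds by aryl migration to the aryl formate, and base-catalysed methanolysis then frees the phenol whose oxygen becomes the C5 oxygen of ring A.

Step 3
Reactants: 4 5-bromo-2,3,4-trimethoxyphenol
Product: 5 1-(benzyloxy)-5-bromo-2,3,4-trimethoxybenzene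
Conditions: BnBr, K2CO3, DMF, rt
Reagents that add atoms: benzyl bromide, BrCc1ccccc1
Why: Williamson ether synthesis on the phenoxide caps the first ring-A oxygen before the second exists, so the two are told apart without any statistical protection.

Step 4
Reactants: 5 1-(benzyloxy)-5-bromo-2,3,4-trimethoxybenzene
Product: 8 3-(benzyloxy)-4,5,6-trimethoxyphenol, via aryllithium 6 (not isolated), via dimethyl arylboronate 7 (not isolated)
Conditions: n-BuLi, THF, –78 °C; B(OMe)3, –78 °C → rt; then AcOH, 30% aq. H2O2, 0 °C → rt
Reagents that add atoms: hydrogen peroxide, OO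
Why: Bromine–lithium exchange at –78 °C outruns any deprotonation, the aryllithium is trapped as a boronate, and boronate oxidation (1,2-aryl shift from boron to oxygen) under acidic peroxide gives the phenol without exposing the electron-rich ring to alkaline oxidant.

Step 5
Reactants: 8 3-(benzyloxy)-4,5,6-trimethoxyphenol
Product: 9 3-(benzyloxy)-2-iodo-4,5,6-trimethoxyphenol
Conditions: NIS, MeCN, 0 °C, dark
Reagents that add atoms: N-iodosuccinimide, O=C1CCC(=O)N1I
Why: Electrophilic aromatic iodination of a phenol can only occur at the single ring C–H, which lies ortho to the hydroxyl and to the benzyloxy group, so the position of iodine is unambiguous.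

Step 6
Reactants: 10 2,5-dihydroxybenzaldehyde
Product: 11 2,5-bis(benzyloxy)benzaldehyde
Conditions: BnBr (2.3 equiv), K2CO3, DMF, N2, rt → 60 °C
Reagents that add atoms: benzyl bromide, BrCc1ccccc1
Why: Double Williamson etherification under inert gas protects the hydroquinone against oxidation and removes the ring-B ortho oxygen as a competing nucleophile in the later annulation.

Step 7
Reactants: 11 2,5-bis(benzyloxy)benzaldehyde
Product: 12 1,4-bis(benzyloxy)-2-ethynylbenzene
Conditions: dimethyl (1-diazo-2-oxopropyl)phosphonate, K2CO3, MeOH/THF, rt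
Reagents that add atoms: dimethyl (1-diazo-2-oxopropyl)phosphonate, CC(=O)C(=[N+]=[N-])P(=O)(OC)OC
Why: In the Ohira–Bestmann form of the Seyferth–Gilbert homologation, methanolysis releases the diazomethylphosphonate anion, which adds to the non-enolisable aldehyde, eliminates phosphate and loses N2 with a 1,2-hydride shift to give the terminal alkyne under conditions that leave benzyl ethers untouched.

Step 8
Reactants: 9 3-(benzyloxy)-2-iodo-4,5,6-trimethoxyphenol; 12 1,4-bis(benzyloxy)-2-ethynylbenzene; 13 carbon monoxide
Product: 16 5-(benzyloxy)-2-[2,5-bis(benzyloxy)phenyl]-6,7,8-trimethoxy-4H-chromen-4-one, via ortho-hydroxyaryl ynone 14 (not isolated), via diethylamino enaminone 15 (not isolated)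
Conditions: PdCl2(dppf) (5 mol %), CO (20 bar), Et2NH, 120 °C, autoclave
Reagents that add atoms: carbon monoxide (compound 13), [C-]#[O+]
Why: Zerovalent palladium, generated from PdCl2(dppf) under CO and amine, inserts into the C–I bond of 9, CO insertion gives a divalent aroylpalladium species, and amine-assisted transfer of the acetylide of 12 followed by reductive elimination delivers ynone 14 (bonds C4a–C4 and C4–C3). Diethylamine then adds to the ynone to give enaminone 15, and the neighbouring phenol displaces the amine by conjugate addition–elimination (bond O1–C2), a net 6-endo-dig closure of ring C that returns the amine. The closest known reaction type is the carbonylative Sonogashira annulation of ortho-iodophenols with terminal aryl alkynes to flavones. No stereocentre is formed. The step needs six-membered flavone closure over five-membered aurone closure, which the secondary amine secures through the enaminone, and carbonylative over direct coupling, which CO pressure and the absence of copper favour. Site selectivity is built into 9: iodine sits on the only carbon that can become C4a, the single free hydroxyl can only become O1, and the benzyl ether on the ring-B ortho oxygen keeps that oxygen from attacking the ynone.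

Step 9
Reactants: 16 5-(benzyloxy)-2-[2,5-bis(benzyloxy)phenyl]-6,7,8-trimethoxy-4H-chromen-4-one
Product: 19 5-(benzyloxy)-2-[2,5-bis(benzyloxy)phenyl]-3-hydroxy-6,7,8-trimethoxy-4H-chromen-4-one, via 3-lithioflavone 17 (not isolated), via flavon-3-ylboronate 18 (not isolated)
Conditions: LDA (1.3 equiv), THF, –78 °C; B(OMe)3, –78 °C → 0 °C; then AcOH, 30% aq. H2O2, 0 °C → rt
Reagents that add atoms: hydrogen peroxide, OO
Why: Carbonyl-directed lithiation of a flavone at C3 (its only vinylic C–H, next to C4=O), borylation and boronate oxidation is a known way from flavones to flavonols, and at –78 °C the amide base should leave the benzylic CH2 groups alone.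

Step 10
Reactants: 19 5-(benzyloxy)-2-[2,5-bis(benzyloxy)phenyl]-3-hydroxy-6,7,8-trimethoxy-4H-chromen-4-one
Product: 20 2-(2,5-dihydroxyphenyl)-3,5-dihydroxy-6,7,8-trimethoxy-4H-chromen-4-one
Conditions: H2 (1 atm), 10% Pd/C, EtOAc/MeOH, rt; filtration and concentration under argon
Reagents that add atoms: none
Why: Catalytic hydrogenolysis should cleave all three benzyl ethers as toluene while the aryl methyl ethers and the vinylogous-ester C2=C3 bond of the flavonol stay intact, and inert handling keeps the freed hydroquinone from oxidising to the quinone.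

Compound list
1 | 2,3,4-trimethoxybenzaldehyde | COc1ccc(C=O)c(OC)c1OC | starting material
2 | 5-bromo-2,3,4-trimethoxybenzaldehyde | COc1c(Br)cc(C=O)c(OC)c1OC | intermediate
3 | 5-bromo-2,3,4-trimethoxyphenyl formate | COc1c(Br)cc(OC=O)c(OC)c1OC | intermediate (not isolated)
4 | 5-bromo-2,3,4-trimethoxyphenol | COc1c(Br)cc(O)c(OC)c1OC | intermediate
5 | 1-(benzyloxy)-5-bromo-2,3,4-trimethoxybenzene | COc1c(Br)cc(OCc2ccccc2)c(OC)c1OC | intermediate
6 | [5-(benzyloxy)-2,3,4-trimethoxyphenyl]lithium | [Li]c1cc(OCc2ccccc2)c(OC)c(OC)c1OC | intermediate (not isolated)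
7 | dimethyl [5-(benzyloxy)-2,3,4-trimethoxyphenyl]boronate | COB(OC)c1cc(OCc2ccccc2)c(OC)c(OC)c1OC | intermediate (not isolated)
8 | 3-(benzyloxy)-4,5,6-trimethoxyphenol | COc1c(O)cc(OCc2ccccc2)c(OC)c1OC | intermediate
9 | 3-(benzyloxy)-2-iodo-4,5,6-trimethoxyphenol | COc1c(O)c(I)c(OCc2ccccc2)c(OC)c1OC | intermediate
10 | 2,5-dihydroxybenzaldehyde | O=Cc1cc(O)ccc1O | starting material
11 | 2,5-bis(benzyloxy)benzaldehyde | O=Cc1cc(OCc2ccccc2)ccc1OCc1ccccc1 | intermediate
12 | 1,4-bis(benzyloxy)-2-ethynylbenzene | C#Cc1cc(OCc2ccccc2)ccc1OCc1ccccc1 | intermediate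
13 | carbon monoxide | [C-]#[O+] | starting material
14 | 1-[2-(benzyloxy)-6-hydroxy-3,4,5-trimethoxyphenyl]-3-[2,5-bis(benzyloxy)phenyl]prop-2-yn-1-one | COc1c(O)c(C(=O)C#Cc2cc(OCc3ccccc3)ccc2OCc2ccccc2)c(OCc2ccccc2)c(OC)c1OC | intermediate (not isolated)
15 | (E)-1-[2-(benzyloxy)-6-hydroxy-3,4,5-trimethoxyphenyl]-3-[2,5-bis(benzyloxy)phenyl]-3-(diethylamino)prop-2-en-1-one | CCN(CC)/C(=C/C(=O)c1c(O)c(OC)c(OC)c(OC)c1OCc1ccccc1)c1cc(OCc2ccccc2)ccc1OCc1ccccc1 | intermediate (not isolated)
16 | 5-(benzyloxy)-2-[2,5-bis(benzyloxy)phenyl]-6,7,8-trimethoxy-4H-chromen-4-one | COc1c(OC)c(OCc2ccccc2)c2c(=O)cc(-c3cc(OCc4ccccc4)ccc3OCc3ccccc3)oc2c1OC | intermediate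
17 | [5-(benzyloxy)-2-[2,5-bis(benzyloxy)phenyl]-6,7,8-trimethoxy-4-oxo-4H-chromen-3-yl]lithium | COc1c(OC)c(OCc2ccccc2)c2c(=O)c([Li])c(-c3cc(OCc4ccccc4)ccc3OCc3ccccc3)oc2c1OC | intermediate (not isolated)
18 | dimethyl [5-(benzyloxy)-2-[2,5-bis(benzyloxy)phenyl]-6,7,8-trimethoxy-4-oxo-4H-chromen-3-yl]boronate | COB(OC)c1c(-c2cc(OCc3ccccc3)ccc2OCc2ccccc2)oc2c(OC)c(OC)c(OC)c(OCc3ccccc3)c2c1=O | intermediate (not isolated)
19 | 5-(benzyloxy)-2-[2,5-bis(benzyloxy)phenyl]-3-hydroxy-6,7,8-trimethoxy-4H-chromen-4-one | COc1c(OC)c(OCc2ccccc2)c2c(=O)c(O)c(-c3cc(OCc4ccccc4)ccc3OCc3ccccc3)oc2c1OC | intermediate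
20 | 2-(2,5-dihydroxyphenyl)-3,5-dihydroxy-6,7,8-trimethoxy-4H-chromen-4-one | COc1c(OC)c(O)c2c(=O)c(O)c(-c3cc(O)ccc3O)oc2c1OC | target

Total step count: 10. Longest linear sequence: 8 steps (steps 1 to 5, then 8, 9 and 10).

Steps most likely to fail

Step 8. Oxidative addition into the electron-rich, doubly ortho-substituted C–I bond may be slow. That would let aminocarbonylation by diethylamine, direct non-carbonylative coupling with benzofuran closure, alkyne oligomerisation or loss of iodine compete. The fallback builds the ynone without palladium or carbon monoxide and sets out from phenol 8. Magnesium-mediated ortho-formylation (MgCl2, Et3N, paraformaldehyde, MeCN, reflux) at the only free ring carbon should give 2-(benzyloxy)-6-hydroxy-3,4,5-trimethoxybenzaldehyde F1. Addition of the lithium acetylide of 12 (n-BuLi, THF, –78 °C → 0 °C, 2.2 equivalents, the first consumed by the phenol) should give racemic 1-[2-(benzyloxy)-6-hydroxy-3,4,5-trimethoxyphenyl]-3-[2,5-bis(benzyloxy)phenyl]prop-2-yn-1-ol F2. MnO2 in CH2Cl2 should oxidise this doubly activated alcohol to ynone 14, now isolated. Et2NH in EtOH at rt should then close 14 through enaminone 15 to flavone 16, where the route is rejoined.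

Step 9. The 3-lithio species may open ring C by β-elimination of the ring-A phenoxide, or the base may deprotonate a benzylic CH2 and trigger Wittig rearrangement. The fallback replaces deprotonation by electrophilic oxygen transfer and sets out from flavone 16. DMDO in acetone/CH2Cl2 (0 °C → rt) should epoxidise the C2=C3 bond to give racemic 6-(benzyloxy)-1a-[2,5-bis(benzyloxy)phenyl]-3,4,5-trimethoxy-1a,7a-dihydro-7H-oxireno[2,3-b]chromen-7-one F3 (the flavone 2,3-epoxide, cis ring fusion enforced). Catalytic p-TsOH in CH2Cl2 should then open the epoxide at C2 and, after loss of the C3 proton, give flavonol 19, where the route is rejoined.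

Step 4. The aryllithium may be protonated or alkylated before borylation, giving reduced arene, and the very electron-rich phenol may be over-oxidised during the peroxide treatment. The fallback replaces the organolithium by catalytic borylation and sets out from bromide 5. Miyaura borylation (B2pin2, PdCl2(dppf), KOAc, dioxane, 90 °C) should give 2-[5-(benzyloxy)-2,3,4-trimethoxyphenyl]-4,4,5,5-tetramethyl-1,3,2-dioxaborolane F4. Oxidation of this isolable boronate (aq. H2O2, NaOH, THF, 0 °C, acidic work-up) should give phenol 8, where the route is rejoined.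

Further compounds
F1 | step 8 | 2-(benzyloxy)-6-hydroxy-3,4,5-trimethoxybenzaldehyde | COc1c(O)c(C=O)c(OCc2ccccc2)c(OC)c1OC
F2 | step 8 | 1-[2-(benzyloxy)-6-hydroxy-3,4,5-trimethoxyphenyl]-3-[2,5-bis(benzyloxy)phenyl]prop-2-yn-1-ol (racemic) | COc1c(O)c(C(O)C#Cc2cc(OCc3ccccc3)ccc2OCc2ccccc2)c(OCc2ccccc2)c(OC)c1OC
F3 | step 9 | 6-(benzyloxy)-1a-[2,5-bis(benzyloxy)phenyl]-3,4,5-trimethoxy-1a,7a-dihydro-7H-oxireno[2,3-b]chromen-7-one (racemic, one enantiomer drawn) | COc1c(OC)c(OCc2ccccc2)c2C(=O)[C@H]3O[C@@]3(c3cc(OCc4ccccc4)ccc3OCc3ccccc3)Oc2c1OC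
F4 | step 4 | 2-[5-(benzyloxy)-2,3,4-trimethoxyphenyl]-4,4,5,5-tetramethyl-1,3,2-dioxaborolane | COc1c(B2OC(C)(C)C(C)(C)O2)cc(OCc2ccccc2)c(OC)c1OC
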